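**Plan**

1. Retrosynthesis: the two Si–O bonds and the hydroquinone/quinone oxidation level of ring B are left for the last step; the C3 stereocentre and the pyran ring are taken back to an achiral 2-(aryloxymethyl)vinyl-1,4-benzoquinone by cutting C4–C4a (and C3–H); C3–C1' is then cut (Suzuki), O1–C2 (Williamson), and both aryl–prenyl bonds (aryllithium allylation).
2. Feature used: ring B is a 1,4-quinone whose C5'=O is conjugated through C6'=C1' with an exocyclic C3=C4 double bond, so C4 becomes the δ-carbon of a dienone; C4a of ring A lies between O1 and the 5-OMe and para to O7. The target's own quinone is the activating group and only has to be reoxidised afterwards.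
3. Forward: ring A phenol (from 5-methoxyresorcinol) is converted to its 2-bromoallyl ether; ring B boronate (from 4-bromoresorcinol) is joined to it by Suzuki coupling (C3–C1'); Teuber oxidation makes ring B a quinone; the pyran ring is then closed at C4–C4a, which returns ring B as the hydroquinone of a 2H-chromene.
4. Stereochemistry: C3 (R) is set in the same flask by chiral phosphoric acid/Hantzsch ester transfer hydrogenation of the ortho-quinone methide (C3=C1'–C2'=O) that the 2'-OH of this hydroquinone makes accessible.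
5. Helpers: a TIPS ether on O7 (pushed toward C8 by the C6 prenyl group, it directs closure to C4a) and a TIPS ether on O4'; both leave in the last step, where air restores the hydroxyquinone.

Key step: step 13

Remark: locants are those of the isoflavan (O1, C2–C4, C4a, C5–C8, C8a; ring B C1'–C6'); prenyl = 3-methylbut-2-en-1-yl, TIPS = triisopropylsilyl, TIPSO = triisopropylsilyloxy; whichever enantiomer of the phosphoric acid delivers (3R) is used.

**Route**

Step 1
Reactants: 1 5-methoxyresorcinol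
Product: 2 1-methoxy-3,5-bis(TIPSO)benzene
Conditions: TIPSCl (2.3 equiv), imidazole, DMF, rt
Reagents that add atoms: triisopropylsilyl chloride, CC(C)[Si](Cl)(C(C)C)C(C)C
Why: Imidazole-promoted silylation of both phenols; the two bulky silyl ethers are needed to steer the bromination that follows.

Step 2
Reactants: 2 1-methoxy-3,5-bis(TIPSO)benzene
Product: 3 2-bromo-1-methoxy-3,5-bis(TIPSO)benzene
Conditions: NBS (1.0 equiv), MeCN, −20 °C → 0 °C
Reagents that add atoms: N-bromosuccinimide, O=C1CCC(=O)N1Br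
Why: Electrophilic aromatic bromination; the position between the two TIPS ethers is shielded, so bromine should enter between OMe and OTIPS, which is ortho/para to all three oxygens.

Step 3
Reactants: 3 2-bromo-1-methoxy-3,5-bis(TIPSO)benzene
Product: 5 1-methoxy-2-prenyl-3,5-bis(TIPSO)benzene, via aryllithium 4 (not isolated)
Conditions: n-BuLi (1.05 equiv), THF, −78 °C; CuI (10 mol %), prenyl bromide, −78 → −30 °C
Reagents that add atoms: prenyl bromide (1-bromo-3-methylbut-2-ene), CC(C)=CCBr
Why: Bromine–lithium exchange followed by copper-catalysed SN2 allylation at the primary carbon of prenyl bromide; the bulky TIPS groups and low temperature should suppress retro-Brook silyl migration.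

Step 4
Reactants: 5 1-methoxy-2-prenyl-3,5-bis(TIPSO)benzene
Product: 6 3-methoxy-4-prenyl-5-(TIPSO)phenol
Conditions: Bu4NF (1.0 equiv), THF, −78 → −40 °C; AcOH quench
Reagents that add atoms: none
Why: Kinetic fluoride desilylation; the silyl ether flanked by two ring hydrogens (para to prenyl) should be cleaved faster than the one shielded by the ortho prenyl group.

Step 5
Reactants: 6 3-methoxy-4-prenyl-5-(TIPSO)phenol; 7 2,3-dibromopropene
Product: 8 5-[(2-bromoprop-2-en-1-yl)oxy]-1-methoxy-2-prenyl-3-(TIPSO)benzene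
Conditions: K2CO3, acetone, 50 °C
Reagents that add atoms: none
Why: Williamson etherification by SN2 at the allylic bromide; the vinylic bromide is inert and the aryl TIPS ether tolerates K2CO3 in acetone.

Step 6
Reactants: 9 4-bromoresorcinol
Product: 10 1-bromo-2,4-bis(methoxymethoxy)benzene
Conditions: MOMCl (2.4 equiv), iPr2NEt, CH2Cl2, 0 °C → rt
Reagents that add atoms: chloromethyl methyl ether, COCCl
Why: MOM protection of both phenols, which installs two ortho-directing groups around the position that must carry the prenyl group.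

Step 7
Reactants: 10 1-bromo-2,4-bis(methoxymethoxy)benzene
Product: 12 1-bromo-2,4-bis(methoxymethoxy)-3-prenylbenzene, via aryllithium 11 (not isolated)
Conditions: LiN(iPr)2 (1.1 equiv), THF, −78 °C; CuI (10 mol %), prenyl bromide, −78 → 0 °C
Reagents that add atoms: prenyl bromide (1-bromo-3-methylbut-2-ene), CC(C)=CCBr
Why: Directed ortho-metalation at the carbon between the two MOM ethers (the amide base avoids bromine–lithium exchange), then SN2 allylation.

Step 8
Reactants: 12 1-bromo-2,4-bis(methoxymethoxy)-3-prenylbenzene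
Product: 13 4-bromo-2-prenylbenzene-1,3-diol
Conditions: HCl (3 M aq, cat.), MeOH, 40 °C, short reaction time
Reagents that add atoms: none
Why: Acid-catalysed acetal methanolysis under mild conditions of the kind used for MOM removal next to prenyl groups.

Step 9
Reactants: 13 4-bromo-2-prenylbenzene-1,3-diol
Product: 14 6-bromo-2-prenyl-3-(TIPSO)phenol
Conditions: TIPSCl (1.05 equiv), imidazole, DMF, 0 °C
Reagents that add atoms: triisopropylsilyl chloride, CC(C)[Si](Cl)(C(C)C)C(C)C
Why: Sterically controlled mono-silylation; the hydroxyl flanked by prenyl and bromine should react much more slowly with the bulky chloride than the one next to a ring hydrogen.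

Step 10
Reactants: 14 6-bromo-2-prenyl-3-(TIPSO)phenol
Product: 15 2-prenyl-6-(4,4,5,5-tetramethyl-1,3,2-dioxaborolan-2-yl)-3-(TIPSO)phenol
Conditions: B2pin2, Pd(dppf)Cl2 (5 mol %), KOAc, 1,4-dioxane, 80 °C
Reagents that add atoms: bis(pinacolato)diboron, CC1(C)OB(OC1(C)C)B1OC(C)(C)C(C)(C)O1
Why: Miyaura borylation of the aryl bromide; free phenols, silyl ethers and isolated alkenes are tolerated.

Step 11
Reactants: 8 5-[(2-bromoprop-2-en-1-yl)oxy]-1-methoxy-2-prenyl-3-(TIPSO)benzene; 15 2-prenyl-6-(pinacolboryl)-3-(TIPSO)phenol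
Product: 16 6-{3-[3-methoxy-4-prenyl-5-(TIPSO)phenoxy]prop-1-en-2-yl}-2-prenyl-3-(TIPSO)phenol
Conditions: Pd(dppf)Cl2 (3 mol %), K3PO4, THF/H2O (10:1), 40 °C
Reagents that add atoms: none
Why: Suzuki–Miyaura coupling at the alkenyl bromide forms C3–C1'; the mild temperature should keep the allyl aryl ether from ionising on zerovalent palladium.

Step 12
Reactants: 16 6-{3-[3-methoxy-4-prenyl-5-(TIPSO)phenoxy]prop-1-en-2-yl}-2-prenyl-3-(TIPSO)phenol
Product: 17 5-{3-[3-methoxy-4-prenyl-5-(TIPSO)phenoxy]prop-1-en-2-yl}-3-prenyl-2-(TIPSO)cyclohexa-2,5-diene-1,4-dione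
Conditions: (KSO3)2NO (2.2 equiv), KH2PO4 buffer (pH 6), acetone/H2O, 0 °C; used without purification
Reagents that add atoms: potassium nitrosodisulfonate, [K+].[K+].[O-]S(=O)(=O)N([O])S(=O)(=O)[O-]
Why: Teuber oxidation; the phenoxyl radical of the only free phenol is trapped at its unsubstituted para position (C5') to give the para-quinone, while silyl ethers, prenyl groups and ring A are not attacked by the nitroxyl radical.

Step 13
Reactants: 17 5-{3-[3-methoxy-4-prenyl-5-(TIPSO)phenoxy]prop-1-en-2-yl}-3-prenyl-2-(TIPSO)cyclohexa-2,5-diene-1,4-dione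
Product: 19 2-[(3R)-5-methoxy-6-prenyl-7-(TIPSO)-3,4-dihydro-2H-chromen-3-yl]-6-prenyl-5-(TIPSO)benzene-1,4-diol, via 2H-chromene hydroquinone 18 (not isolated)
Conditions: HFIP/CH2Cl2 (1:1), 0 °C → rt, Ar, dilute; evaporate; then TRIP phosphoric acid (10 mol %, the enantiomer that gives 19), Hantzsch ester (1.3 equiv), toluene, 35 °C
Reagents that add atoms: none
Why: Proposed new method: hydrogen bonding of HFIP to the C5' carbonyl activates the dienone O=C5'–C6'=C1'–C3=C4, and C4a of ring A attacks its δ-carbon C4 in an intramolecular Friedel–Crafts 1,6-addition that closes the pyran ring in the 6-endo-trig mode; rearomatisation of ring A and loss of a C4 proton from the resulting ortho-quinone methide enol give the 2H-chromene hydroquinone 18, the more stable isomer of 17. After the quinone is consumed, the chiral acid, bound to the 2'-OH, protonates C4 of 18, regenerates the ortho-quinone methide (C3=C1'–C2'=O) as a chiral ion pair, and the Hantzsch ester delivers hydride to one face of C3. The closest known reaction types are the acid- or HFIP-promoted Friedel–Crafts conjugate arylation of quinones and quinone methides, and the phosphoric acid/Hantzsch ester transfer hydrogenation of ortho-hydroxystyrenes through ortho-quinone methides. The single new stereocentre C3 is controlled by the catalyst. Closure at C4a and not at C8 is secured by the TIPS ether on O7, which the C6 prenyl group forces toward C8, and six-membered closure at C4 is preferred over seven-membered closure at C6'. The reductant is added only after the cyclisation, because it would otherwise reduce the quinone and remove the activation.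

Step 14
Reactants: 19 2-[(3R)-5-methoxy-6-prenyl-7-(TIPSO)-3,4-dihydro-2H-chromen-3-yl]-6-prenyl-5-(TIPSO)benzene-1,4-diol
Product: 21 2-hydroxy-5-[(3R)-7-hydroxy-5-methoxy-6-prenyl-3,4-dihydro-2H-chromen-3-yl]-3-prenylcyclohexa-2,5-diene-1,4-dione, via benzenetriol 20 (not isolated)
Conditions: Bu4NF (2.4 equiv), AcOH (2.4 equiv), THF, 0 °C → rt, Ar; then pH 7 phosphate buffer/EtOAc, air, rt
Reagents that add atoms: none
Why: Buffered fluoride cleavage of both aryl silyl ethers, then autoxidation of the 1,2,4-benzenetriol to the 2-hydroxy-1,4-benzoquinone; the ring A phenol is much harder to oxidise, and buffering protects the C3–H next to the new quinone from epimerisation.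

**Compound list**

1 | 5-methoxyresorcinol (5-methoxybenzene-1,3-diol) | COc1cc(O)cc(O)c1 | starting material
2 | 1-methoxy-3,5-bis(triisopropylsilyloxy)benzene | COc1cc(O[Si](C(C)C)(C(C)C)C(C)C)cc(O[Si](C(C)C)(C(C)C)C(C)C)c1 | intermediate
3 | 2-bromo-1-methoxy-3,5-bis(triisopropylsilyloxy)benzene | COc1cc(O[Si](C(C)C)(C(C)C)C(C)C)cc(O[Si](C(C)C)(C(C)C)C(C)C)c1Br | intermediate
4 | [2-methoxy-4,6-bis(triisopropylsilyloxy)phenyl]lithium | COc1cc(O[Si](C(C)C)(C(C)C)C(C)C)cc(O[Si](C(C)C)(C(C)C)C(C)C)c1[Li] | intermediate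
5 | 1-methoxy-2-(3-methylbut-2-en-1-yl)-3,5-bis(triisopropylsilyloxy)benzene | COc1cc(O[Si](C(C)C)(C(C)C)C(C)C)cc(O[Si](C(C)C)(C(C)C)C(C)C)c1CC=C(C)C | intermediate
6 | 3-methoxy-4-(3-methylbut-2-en-1-yl)-5-(triisopropylsilyloxy)phenol | COc1cc(O)cc(O[Si](C(C)C)(C(C)C)C(C)C)c1CC=C(C)C | intermediate
7 | 2,3-dibromopropene | BrCC(Br)=C | starting material
8 | 5-[(2-bromoprop-2-en-1-yl)oxy]-1-methoxy-2-(3-methylbut-2-en-1-yl)-3-(triisopropylsilyloxy)benzene | COc1cc(OCC(Br)=C)cc(O[Si](C(C)C)(C(C)C)C(C)C)c1CC=C(C)C | intermediate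
9 | 4-bromoresorcinol (4-bromobenzene-1,3-diol) | Oc1ccc(Br)c(O)c1 | starting material
10 | 1-bromo-2,4-bis(methoxymethoxy)benzene | COCOc1ccc(Br)c(OCOC)c1 | intermediate
11 | [3-bromo-2,6-bis(methoxymethoxy)phenyl]lithium | COCOc1ccc(Br)c(OCOC)c1[Li] | intermediate
12 | 1-bromo-2,4-bis(methoxymethoxy)-3-(3-methylbut-2-en-1-yl)benzene | COCOc1ccc(Br)c(OCOC)c1CC=C(C)C | intermediate
13 | 4-bromo-2-(3-methylbut-2-en-1-yl)benzene-1,3-diol | Oc1ccc(Br)c(O)c1CC=C(C)C | intermediate
14 | 6-bromo-2-(3-methylbut-2-en-1-yl)-3-(triisopropylsilyloxy)phenol | CC(C)[Si](Oc1ccc(Br)c(O)c1CC=C(C)C)(C(C)C)C(C)C | intermediate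
15 | 2-(3-methylbut-2-en-1-yl)-6-(4,4,5,5-tetramethyl-1,3,2-dioxaborolan-2-yl)-3-(triisopropylsilyloxy)phenol | CC(C)[Si](Oc1ccc(B2OC(C)(C)C(C)(C)O2)c(O)c1CC=C(C)C)(C(C)C)C(C)C | intermediate
16 | 6-{3-[3-methoxy-4-(3-methylbut-2-en-1-yl)-5-(triisopropylsilyloxy)phenoxy]prop-1-en-2-yl}-2-(3-methylbut-2-en-1-yl)-3-(triisopropylsilyloxy)phenol | COc1cc(OCC(=C)c2ccc(O[Si](C(C)C)(C(C)C)C(C)C)c(CC=C(C)C)c2O)cc(O[Si](C(C)C)(C(C)C)C(C)C)c1CC=C(C)C | intermediate
17 | 5-{3-[3-methoxy-4-(3-methylbut-2-en-1-yl)-5-(triisopropylsilyloxy)phenoxy]prop-1-en-2-yl}-3-(3-methylbut-2-en-1-yl)-2-(triisopropylsilyloxy)cyclohexa-2,5-diene-1,4-dione | COc1cc(OCC(=C)C2=CC(=O)C(O[Si](C(C)C)(C(C)C)C(C)C)=C(CC=C(C)C)C2=O)cc(O[Si](C(C)C)(C(C)C)C(C)C)c1CC=C(C)C | intermediate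
18 | 2-[5-methoxy-6-(3-methylbut-2-en-1-yl)-7-(triisopropylsilyloxy)-2H-chromen-3-yl]-6-(3-methylbut-2-en-1-yl)-5-(triisopropylsilyloxy)benzene-1,4-diol | COc1c(CC=C(C)C)c(O[Si](C(C)C)(C(C)C)C(C)C)cc2OCC(=Cc12)c1cc(O)c(O[Si](C(C)C)(C(C)C)C(C)C)c(CC=C(C)C)c1O | intermediate
19 | 2-[(3R)-5-methoxy-6-(3-methylbut-2-en-1-yl)-7-(triisopropylsilyloxy)-3,4-dihydro-2H-chromen-3-yl]-6-(3-methylbut-2-en-1-yl)-5-(triisopropylsilyloxy)benzene-1,4-diol | COc1c(CC=C(C)C)c(O[Si](C(C)C)(C(C)C)C(C)C)cc2c1C[C@H](c1cc(O)c(O[Si](C(C)C)(C(C)C)C(C)C)c(CC=C(C)C)c1O)CO2 | intermediate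
20 | 5-[(3R)-7-hydroxy-5-methoxy-6-(3-methylbut-2-en-1-yl)-3,4-dihydro-2H-chromen-3-yl]-3-(3-methylbut-2-en-1-yl)benzene-1,2,4-triol | COc1c(CC=C(C)C)c(O)cc2c1C[C@H](c1cc(O)c(O)c(CC=C(C)C)c1O)CO2 | intermediate
21 | 2-hydroxy-5-[(3R)-7-hydroxy-5-methoxy-6-(3-methylbut-2-en-1-yl)-3,4-dihydro-2H-chromen-3-yl]-3-(3-methylbut-2-en-1-yl)cyclohexa-2,5-diene-1,4-dione | COc1c(CC=C(C)C)c(O)cc2c1C[C@H](C1=CC(=O)C(O)=C(CC=C(C)C)C1=O)CO2 | target

**Totals and risks**

Total step count: 14. Longest linear sequence: 9 steps (steps 1–5 or steps 6–10, followed by steps 11–14).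

Steps most likely to fail:

(1) Step 13. What may go wrong:
- dimerisation or polymerisation of the vinylquinone before it cyclises;
- slow 1,6-addition, because ring A is only as nucleophilic as a trialkoxybenzene;
- redox exchange between the hydroquinone formed and quinone not yet cyclised;
- ring closure at C8 instead of C4a;
- low face selectivity in the hydride transfer, since C3 is flanked by two ring methylenes;
- competing protonation at C3, which would give a ring-A-stabilised C4 cation and racemic reduction.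

Fallback by known chemistry, setting out from 6 and coming back at 21: bromination of 6 ortho to the free hydroxyl on the methoxy side (NBS, CH2Cl2, −78 °C) should give 2-bromo-3-methoxy-4-prenyl-5-(triisopropylsilyloxy)phenol F1. Alkylation with 7 (K2CO3, acetone) gives the bromoallyl ether F2, and Suzuki coupling with 15 at the alkenyl bromide (Pd(dppf)Cl2, K3PO4, 40 °C; the hindered aryl bromide is left) gives the 1,1-disubstituted alkene F3. Enantioselective copper-catalysed protoboration of this alkene (CuCl, chiral ligand, NaOtBu, B2pin2, MeOH) sets C3 and gives the primary boronate F4. Intramolecular B-alkyl Suzuki–Miyaura coupling (Pd(OAc)2, RuPhos, K3PO4, toluene/H2O, 80 °C) closes the pyran ring at the marked aryl carbon and gives the (3R)-isoflavan phenol F5. Teuber oxidation of its ring B phenol gives the bis-silylated isoflavan quinone F6, and Bu4NF/AcOH then gives 21.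

(2) Step 12. What may go wrong: radical coupling at the styrene terminus next to the phenoxyl radical, or premature cyclisation followed by over-oxidation of the hydroquinone formed.

Fallback, setting out from 14 and 8 and coming back at 17, with ring B oxidised before the coupling: Teuber oxidation of 14 gives 5-bromo-3-prenyl-2-(triisopropylsilyloxy)-1,4-benzoquinone F7. Miyaura borylation of the alkenyl bromide 8 (PdCl2(PPh3)2, PPh3, KOPh, B2pin2, toluene, 50 °C) gives the alkenylboronate F8. Suzuki coupling of F7 with F8 under anhydrous conditions (Pd(PPh3)4, CsF, 1,4-dioxane, 60 °C) gives 17.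

(3) Step 4. What may go wrong: insufficient discrimination between the two silyl ethers, with cleavage at the hindered site or of both groups.

Fallback, setting out from 5 and coming back at 8, which moves the site discrimination from silyl cleavage to O-alkylation: excess Bu4NF removes both silyl groups to give 5-methoxy-4-prenylbenzene-1,3-diol F9. Mono-alkylation with 7 (1.0 equiv, K2CO3, acetone, rt) at the hydroxyl that has no ortho substituent gives 5-[(2-bromoprop-2-en-1-yl)oxy]-3-methoxy-2-prenylphenol F10. Silylation of the remaining hindered phenol (TIPSOTf, 2,6-lutidine, CH2Cl2) gives 8.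

Further compounds
F1 | step 13 | 2-bromo-3-methoxy-4-(3-methylbut-2-en-1-yl)-5-(triisopropylsilyloxy)phenol | COc1c(Br)c(O)cc(O[Si](C(C)C)(C(C)C)C(C)C)c1CC=C(C)C
F2 | step 13 | 2-bromo-1-[(2-bromoprop-2-en-1-yl)oxy]-3-methoxy-4-(3-methylbut-2-en-1-yl)-5-(triisopropylsilyloxy)benzene | COc1c(Br)c(OCC(Br)=C)cc(O[Si](C(C)C)(C(C)C)C(C)C)c1CC=C(C)C
F3 | step 13 | 6-{3-[2-bromo-3-methoxy-4-(3-methylbut-2-en-1-yl)-5-(triisopropylsilyloxy)phenoxy]prop-1-en-2-yl}-2-(3-methylbut-2-en-1-yl)-3-(triisopropylsilyloxy)phenol | COc1c(Br)c(OCC(=C)c2ccc(O[Si](C(C)C)(C(C)C)C(C)C)c(CC=C(C)C)c2O)cc(O[Si](C(C)C)(C(C)C)C(C)C)c1CC=C(C)C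
F4 | step 13 | 6-{(2R)-1-[2-bromo-3-methoxy-4-(3-methylbut-2-en-1-yl)-5-(triisopropylsilyloxy)phenoxy]-3-(4,4,5,5-tetramethyl-1,3,2-dioxaborolan-2-yl)propan-2-yl}-2-(3-methylbut-2-en-1-yl)-3-(triisopropylsilyloxy)phenol | COc1c(Br)c(OC[C@H](CB2OC(C)(C)C(C)(C)O2)c2ccc(O[Si](C(C)C)(C(C)C)C(C)C)c(CC=C(C)C)c2O)cc(O[Si](C(C)C)(C(C)C)C(C)C)c1CC=C(C)C
F5 | step 13 | 6-[(3R)-5-methoxy-6-(3-methylbut-2-en-1-yl)-7-(triisopropylsilyloxy)-3,4-dihydro-2H-chromen-3-yl]-2-(3-methylbut-2-en-1-yl)-3-(triisopropylsilyloxy)phenol | COc1c(CC=C(C)C)c(O[Si](C(C)C)(C(C)C)C(C)C)cc2c1C[C@H](c1ccc(O[Si](C(C)C)(C(C)C)C(C)C)c(CC=C(C)C)c1O)CO2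
F6 | step 13 | 5-[(3R)-5-methoxy-6-(3-methylbut-2-en-1-yl)-7-(triisopropylsilyloxy)-3,4-dihydro-2H-chromen-3-yl]-3-(3-methylbut-2-en-1-yl)-2-(triisopropylsilyloxy)cyclohexa-2,5-diene-1,4-dione | COc1c(CC=C(C)C)c(O[Si](C(C)C)(C(C)C)C(C)C)cc2c1C[C@H](C1=CC(=O)C(O[Si](C(C)C)(C(C)C)C(C)C)=C(CC=C(C)C)C1=O)CO2
F7 | step 12 | 5-bromo-3-(3-methylbut-2-en-1-yl)-2-(triisopropylsilyloxy)cyclohexa-2,5-diene-1,4-dione | CC(C)[Si](OC1=C(CC=C(C)C)C(=O)C(Br)=CC1=O)(C(C)C)C(C)C
F8 | step 12 | 2-{3-[3-methoxy-4-(3-methylbut-2-en-1-yl)-5-(triisopropylsilyloxy)phenoxy]prop-1-en-2-yl}-4,4,5,5-tetramethyl-1,3,2-dioxaborolane | COc1cc(OCC(=C)B2OC(C)(C)C(C)(C)O2)cc(O[Si](C(C)C)(C(C)C)C(C)C)c1CC=C(C)C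
F9 | step 4 | 5-methoxy-4-(3-methylbut-2-en-1-yl)benzene-1,3-diol | COc1cc(O)cc(O)c1CC=C(C)C
F10 | step 4 | 5-[(2-bromoprop-2-en-1-yl)oxy]-3-methoxy-2-(3-methylbut-2-en-1-yl)phenol | COc1cc(OCC(Br)=C)cc(O)c1CC=C(C)C
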